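The readings were generated by integration on assumed constants; scatter was added.

The ratio [reagent]/[starting material] in the delta flask is 0.800, below one, so reagent is the limiting reagent and you can follow one reagent molecule to its end.

common to all: starting material 0.18 M
- delta: reagent 0.144 M; temperature 60 °C; the very flask that is asked about, followed so far
- eta: reagent 0.096 M; temperature 45 °C; run made earlier
- flask: reagent 0.144 M; temperature 60 °C; time 30 h

- delta (time / h: single product / %): 1.33: 26; 4.00: 23; 6.00: 29; 10.0: 27; 15.0: 26; 20.0: 24; 25.0: 24
- eta (time / h: single product / %): 0.333: 12; 0.667: 10; 1.00: 10; 1.33: 8; 2.00: 7; 3.00: 7

(scatter of a reading: 2 percentage points)

- midnight: at 30 h take out 90 % of the single product then present, then wait 15 h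
- noon: at 30 h add reagent, 50.0 % of the amount charged, then wait 15 h
- summer: at 30 h raise the temperature by 20 K, then wait 15 h
- dusk: change nothing and wait 15 h more

- single product that was removed still counts
- the analysis behind the earlier runs scatters by 2 percentage points, standard deviation
- candidate steps: starting material + reagent -> single product + by-product; reagent + single product -> bis adduct + by-product; single product <-> isomer of the product
- additions bring no volume worth counting

* single product, in percent of the starting material first charged, at 30 h
* the option that brings most further single product ("none" if no option brings more than 2 percentage points) (midnight / noon / summer / dusk / none)
* single product present, with what was taken out counted in, in percent of the starting material first charged, after midnight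
* single product present, with what was taken out counted in, in percent of the starting material first charged, after noon

The delta readings show no clear trend against their scatter of 2 percentage points, so take their mean, 25.6 %, for 30 h. Divided by the ratio, that reading puts 0.320 of the charged reagent in single product. The delta readings therefore give 0.470 for the plateau odds: single product against everything else a charged reagent molecule ends as. The last two eta readings average 7.00 %, which gives odds of 0.151.

Eta differs from delta in its ratio as well as its temperature, you object. Dividing by the charge removes the plain effect of the ratio, and the rest stays a doubt. If you read the rise in the odds as an Arrhenius law, it has an apparent energy of 66.7 kJ/mol. Then 20 K more gives odds of 1.84, a gain of 26 points.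

But eta rests on two noisy readings. Take 10 % as its plateau instead: its odds become 0.231, and the gain is still 16 points. A worse doubt remains. These odds come from fresh runs, whereas summer heats a flask whose readings already stand flat, and of the candidate steps single product ⇌ isomer of the product is the one that needs no reagent, so treat the figure as high.

Now the rivals. If the share of single product in its pool with the isomer of the product returns after removal, midnight gains the share taken out, times the single product, times the part of the pool that is isomer of the product. If the whole charged reagent sat in that pool, the share would be 0.320 and the gain 16 points. Noon, reckoned at the same chance per molecule, comes to 13 points, and added reagent can attack single product too. Summer leads on the first figure and stands level with midnight on the second, so that is my choice.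

The forecast gave 25.5 %, midnight, 39 % and 28 %, and of the heat it said: “Heating is uncertain.”

The flask gives 24.5 % and 37.7 % and 26.6 %; the best option is summer, with 22 points against 13 points for midnight, 2.1 points for noon and 0 points for dusk.

    starting material + reagent → single product + by-product (k = 0.0140 /M/s, Ea = 61.0 kJ/mol)
    reagent + single product → bis adduct + by-product (k = 0.00620 /M/s, Ea = 73.0 kJ/mol)
    single product ⇌ isomer of the product (K = 1.50, k = 0.00960 /s, Ea = 83.0 kJ/mol, ΔH = −75.0 kJ/mol)
    (constants at 60 °C)

Starting material and reagent made single product, half of that turnover done by 0.0825 h, and single product passed on to bis adduct, half done by 0.197 h, while reagent was there. At 3.00 h reagent stood at 0 %, and at 30.0 h the flask held 24.5 % single product beside 36.8 % isomer of the product. Carried to the repeat at 35 °C, the odds of 0.470 give 5.00 %, and that neighbour flask holds 4.93 %.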